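**Strategy**

With the cyclopentane numbered C1 (quaternary), C2 (CH2OAr), C3 (methyl), C4 (CH2), C5 (isobutenyl), the ring is read as a norbornene whose etheno bridge has been cut: C3, C4, C5, the C3-methyl carbon and the vinylic CH on C5 are the five carbons of cyclopentadiene, which is why methyl and isobutenyl are cis. One catalytic enantioselective Diels–Alder reaction of cyclopentadiene with an (E)-4-silyloxycrotonate thus forms the C1–C5 and C2–C3 bonds together and sets C2, C3 and C5. Ozonolysis later frees the two bridge carbons; lactonisation onto the endo ester tells them apart, and the cis-fused lactone directs the quaternary methylation.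

Key step: step 3

Assumption: the (R)-configured oxazaborolidinium catalyst is taken to deliver the (1S,2R,3R,4R) adduct 5; if its facial sense is the opposite one, the equally available (S)-catalyst is used. TBDPS = tert-butyldiphenylsilyl.

**Route**

Step 1
Reactants: 1 monoethyl fumarate
Product: 2 ethyl (2E)-4-hydroxybut-2-enoate
Conditions: BH3·SMe2 (1.0 equiv), THF, −10 → 20 °C; MeOH quench
Reagents that add atoms: none
Why: Chemoselective borane reduction of a carboxylic acid (acyloxyborane activation) in the presence of an ester and a conjugated alkene, leaving the (E)-geometry untouched.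

Step 2
Reactants: 2 ethyl (2E)-4-hydroxybut-2-enoate
Product: 3 ethyl (2E)-4-[(tert-butyldiphenylsilyl)oxy]but-2-enoate
Conditions: TBDPSCl, imidazole, CH2Cl2, 0 → 20 °C
Reagents that add atoms: tert-butyl(chloro)diphenylsilane, CC(C)(C)[Si](Cl)(c1ccccc1)c1ccccc1
Why: Standard silylation of a primary allylic alcohol; the TBDPS ether should survive the Lewis acid, enolate, hydride, ylide and oxidation steps that follow.

Step 3
Reactants: 3 ethyl (2E)-4-[(tert-butyldiphenylsilyl)oxy]but-2-enoate; 4 cyclopenta-1,3-diene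
Product: 5 ethyl (1S,2R,3R,4R)-3-{[(tert-butyldiphenylsilyl)oxy]methyl}bicyclo[2.2.1]hept-5-ene-2-carboxylate (ester endo, CH2OSi exo)
Conditions: 4 (5 equiv), (R)-o-tolyl-CBS oxazaborolidine·Tf2NH (20 mol %), CH2Cl2, −20 → 4 °C
Reagents that add atoms: none
Why: The cationic oxazaborolidine binds the ester carbonyl of 3 and lowers its LUMO, and cyclopentadiene adds across the (E)-alkene in a concerted, asynchronous [π4s+π2s] Diels–Alder reaction that forms the C1–C2 and C3–C4 σ-bonds of the norbornene (the later C5–C1 and C2–C3 bonds of the cyclopentane) in one operation. The closest known reactions are the oxazaborolidinium-catalysed additions of cyclopentadiene to crotonate and fumarate esters. The six-membered ring is closed by suprafacial addition to both termini of the s-cis-locked diene, which at the same time creates the five-membered ring C1–C2–C3–C4–C7 that survives as the cyclopentane. The two bridgehead centres are cis by necessity because both bonds are made to one face of the cyclic diene, C2 and C3 are trans because the (E)-geometry of 3 is transferred suprafacially, the ester is placed endo by secondary orbital overlap reinforced by the Lewis acid, and the absolute sense is set by the catalyst, which shields one enantioface of the bound enoate. The step needs endo and enantiofacial selectivity; the first is secured by Lewis-acid activation of a dienophile with a single acyl group trans to a non-conjugating CH2OSi group, the second by the catalyst. Regioselectivity does not arise because the diene is symmetric.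

Step 4
Reactants: 5 ethyl (1S,2R,3R,4R)-3-{[(tert-butyldiphenylsilyl)oxy]methyl}bicyclo[2.2.1]hept-5-ene-2-carboxylate
Product: 8 (3aR,5S,6R,6aR)-6-{[(tert-butyldiphenylsilyl)oxy]methyl}-5-(hydroxymethyl)hexahydro-1H-cyclopenta[c]furan-1-one, via secondary ozonide 6 (not isolated), via ethyl (1R,2R,3S,5R)-2-{[(tert-butyldiphenylsilyl)oxy]methyl}-3,5-bis(hydroxymethyl)cyclopentane-1-carboxylate 7 (not isolated)
Conditions: O3, CH2Cl2, −78 °C; then NaBH4, MeOH, −78 → 0 °C; aq. citric acid, PPTS (cat.), CH2Cl2, 20 °C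
Reagents that add atoms: ozone, [O-][O+]=O
Why: Ozonolysis of the strained alkene and borohydride reduction of the ozonide give the cis-1,3-bis(hydroxymethyl) ester, in which only the CH2OH cis-vicinal to the former endo ester can close a γ-lactone, so the two termini are told apart without a protecting group and no stereocentre is created.

Step 5
Reactants: 8 (3aR,5S,6R,6aR)-6-{[(tert-butyldiphenylsilyl)oxy]methyl}-5-(hydroxymethyl)hexahydro-1H-cyclopenta[c]furan-1-one
Product: 11 (3aR,5S,6R,6aR)-6-{[(tert-butyldiphenylsilyl)oxy]methyl}-5-methylhexahydro-1H-cyclopenta[c]furan-1-one, via N-alkyl-N-(2-nitrobenzenesulfonyl)hydrazine 9 (not isolated), via monoalkyl diazene 10 (not isolated)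
Conditions: PPh3, DEAD, 2-nitrobenzenesulfonylhydrazide (NBSH), THF, −30 → 23 °C
Reagents that add atoms: none
Why: Myers reductive deoxygenation: Mitsunobu N-alkylation of NBSH, loss of sulfinic acid and fragmentation of the monoalkyl diazene with loss of N2 should turn the unhindered primary CH2OH into CH3 without touching the lactone.

Step 6
Reactants: 11 (3aR,5S,6R,6aR)-6-{[(tert-butyldiphenylsilyl)oxy]methyl}-5-methylhexahydro-1H-cyclopenta[c]furan-1-one
Product: 13 (3aR,5S,6R,6aR)-6-{[(tert-butyldiphenylsilyl)oxy]methyl}-5,6a-dimethylhexahydro-1H-cyclopenta[c]furan-1-one, via lithium enolate 12 (not isolated)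
Conditions: LDA (1.2 equiv), THF, −78 °C; MeI (3 equiv), −78 → −20 °C
Reagents that add atoms: iodomethane, CI
Why: Lactone enolate alkylation at the ring-fusion carbon: a trans-fused bicyclo[3.3.0] lactone is prohibitively strained, so MeI must enter on the face opposite the lactone CH2, which sets the quaternary centre with methyl cis to the CH2OSi group.

Step 7
Reactants: 13 (3aR,5S,6R,6aR)-6-{[(tert-butyldiphenylsilyl)oxy]methyl}-5,6a-dimethylhexahydro-1H-cyclopenta[c]furan-1-one
Product: 14 (3aR,5S,6R,6aR)-6-{[(tert-butyldiphenylsilyl)oxy]methyl}-5,6a-dimethylhexahydro-1H-cyclopenta[c]furan-1-ol (mixture of anomers)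
Conditions: DIBAL-H (1.2 equiv), CH2Cl2, −78 °C; Rochelle salt
Reagents that add atoms: none
Why: Low-temperature DIBAL-H half-reduction of a γ-lactone stops at the lactol through the stable aluminium hemiacetal; the anomeric centre is of no consequence.

Step 8
Reactants: 14 (3aR,5S,6R,6aR)-6-{[(tert-butyldiphenylsilyl)oxy]methyl}-5,6a-dimethylhexahydro-1H-cyclopenta[c]furan-1-ol
Product: 15 methyl (2E)-3-[(1R,2R,3S,5R)-2-{[(tert-butyldiphenylsilyl)oxy]methyl}-5-(hydroxymethyl)-1,3-dimethylcyclopentyl]prop-2-enoate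
Conditions: Ph3P=CHCO2Me (3 equiv), PhCO2H (cat.), toluene, 90 °C
Reagents that add atoms: methyl (triphenyl-λ5-phosphanylidene)acetate, COC(=O)C=P(c1ccccc1)(c1ccccc1)c1ccccc1
Why: Wittig olefination of the open hydroxy-aldehyde tautomer with a stabilised ylide gives the (E)-enoate, and neutral to slightly acidic conditions are chosen to keep the freed alcohol from adding back to the enoate.

Step 9
Reactants: 15 methyl (2E)-3-[(1R,2R,3S,5R)-2-{[(tert-butyldiphenylsilyl)oxy]methyl}-5-(hydroxymethyl)-1,3-dimethylcyclopentyl]prop-2-enoate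
Product: 16 methyl 3-[(1R,2R,3S,5R)-2-{[(tert-butyldiphenylsilyl)oxy]methyl}-5-(hydroxymethyl)-1,3-dimethylcyclopentyl]propanoate
Conditions: H2 (1 atm), 10 % Pd/C, EtOAc, 20 °C
Reagents that add atoms: none
Why: Heterogeneous hydrogenation of the only C=C bond present at this stage; silyl ether, ester and alcohol are inert.

Step 10
Reactants: 16 methyl 3-[(1R,2R,3S,5R)-2-{[(tert-butyldiphenylsilyl)oxy]methyl}-5-(hydroxymethyl)-1,3-dimethylcyclopentyl]propanoate
Product: 17 methyl 3-[(1S,2R,3S,5R)-2-{[(tert-butyldiphenylsilyl)oxy]methyl}-5-formyl-1,3-dimethylcyclopentyl]propanoate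
Conditions: Dess–Martin periodinane, NaHCO3, CH2Cl2, 0 → 20 °C
Reagents that add atoms: none
Why: Dess–Martin oxidation of a primary alcohol to the aldehyde under buffered conditions that should not epimerise the α-centre.

Step 11
Reactants: 17 methyl 3-[(1S,2R,3S,5R)-2-{[(tert-butyldiphenylsilyl)oxy]methyl}-5-formyl-1,3-dimethylcyclopentyl]propanoate
Product: 18 methyl 3-[(1R,2R,3S,5S)-2-{[(tert-butyldiphenylsilyl)oxy]methyl}-1,3-dimethyl-5-(2-methylprop-1-en-1-yl)cyclopentyl]propanoate
Conditions: iPrPPh3+ I−, n-BuLi, THF, 0 °C; then 17, −78 → 0 °C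
Reagents that add atoms: isopropyltriphenylphosphonium iodide, CC(C)[P+](c1ccccc1)(c1ccccc1)c1ccccc1.[I-]
Why: Wittig olefination with the non-stabilised isopropylidene ylide installs the trisubstituted alkene; at −78 °C the aldehyde reacts far faster than the methyl ester and the hindered α-centre should not be enolised.

Step 12
Reactants: 18 methyl 3-[(1R,2R,3S,5S)-2-{[(tert-butyldiphenylsilyl)oxy]methyl}-1,3-dimethyl-5-(2-methylprop-1-en-1-yl)cyclopentyl]propanoate
Product: 19 methyl 3-[(1R,2R,3S,5S)-2-(hydroxymethyl)-1,3-dimethyl-5-(2-methylprop-1-en-1-yl)cyclopentyl]propanoate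
Conditions: TBAF, THF, 0 → 20 °C
Reagents that add atoms: none
Why: Fluoride-mediated cleavage of the silyl ether, driven by the Si–F bond; ester and alkene are untouched.

Step 13
Reactants: 19 methyl 3-[(1R,2R,3S,5S)-2-(hydroxymethyl)-1,3-dimethyl-5-(2-methylprop-1-en-1-yl)cyclopentyl]propanoate; 20 umbelliferone
Product: 21 methyl 3-[(1R,2R,3S,5S)-1,3-dimethyl-5-(2-methylprop-1-en-1-yl)-2-{[(2-oxo-2H-chromen-7-yl)oxy]methyl}cyclopentyl]propanoate
Conditions: PPh3, DIAD, THF, 0 → 40 °C
Reagents that add atoms: none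
Why: Mitsunobu etherification, in which the phenol (pKa about 7.7) displaces the alkoxyphosphonium ion of the primary alcohol; no stereocentre is involved.

Step 14
Reactants: 21 methyl 3-[(1R,2R,3S,5S)-1,3-dimethyl-5-(2-methylprop-1-en-1-yl)-2-{[(2-oxo-2H-chromen-7-yl)oxy]methyl}cyclopentyl]propanoate
Product: 23 ferulsinaic acid, 3-[(1R,2R,3S,5S)-1,3-dimethyl-5-(2-methylprop-1-en-1-yl)-2-{[(2-oxo-2H-chromen-7-yl)oxy]methyl}cyclopentyl]propanoic acid, via ring-opened (Z)-2-hydroxycinnamic diacid 22 (not isolated)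
Conditions: LiOH (3 equiv), THF/H2O, 20 °C; then 1 M HCl to pH 2, 20 °C
Reagents that add atoms: lithium hydroxide, [Li+].[OH-]
Why: Saponification of the methyl ester; the coumarin lactone opens reversibly to the (Z)-2-hydroxycinnamate and should re-close on acidification.

**Compound list**

1 | monoethyl fumarate, (2E)-4-ethoxy-4-oxobut-2-enoic acid | CCOC(=O)/C=C/C(=O)O | starting material
2 | ethyl (2E)-4-hydroxybut-2-enoate | CCOC(=O)/C=C/CO | intermediate
3 | ethyl (2E)-4-[(tert-butyldiphenylsilyl)oxy]but-2-enoate | CCOC(=O)/C=C/CO[Si](c1ccccc1)(c1ccccc1)C(C)(C)C | intermediate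
4 | cyclopenta-1,3-diene (cracked from commercial dicyclopentadiene) | C1=CC=CC1 | starting material
5 | ethyl (1S,2R,3R,4R)-3-{[(tert-butyldiphenylsilyl)oxy]methyl}bicyclo[2.2.1]hept-5-ene-2-carboxylate (2-endo ester, 3-exo CH2OSi) | C1=C[C@@H]2C[C@H]1[C@@H](CO[Si](c3ccccc3)(c3ccccc3)C(C)(C)C)[C@@H]2C(=O)OCC | intermediate
6 | secondary ozonide (1,2,4-trioxolane) of 5, ozonide carbons unspecified | C13OOC(O3)[C@@H]2C[C@H]1[C@@H](CO[Si](c4ccccc4)(c4ccccc4)C(C)(C)C)[C@@H]2C(=O)OCC | intermediate (not isolated)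
7 | ethyl (1R,2R,3S,5R)-2-{[(tert-butyldiphenylsilyl)oxy]methyl}-3,5-bis(hydroxymethyl)cyclopentane-1-carboxylate | OC[C@@H]1C[C@H](CO)[C@@H](CO[Si](c2ccccc2)(c2ccccc2)C(C)(C)C)[C@@H]1C(=O)OCC | intermediate (not isolated)
8 | (3aR,5S,6R,6aR)-6-{[(tert-butyldiphenylsilyl)oxy]methyl}-5-(hydroxymethyl)hexahydro-1H-cyclopenta[c]furan-1-one (cis-fused) | O=C1OC[C@@H]2C[C@H](CO)[C@@H](CO[Si](c3ccccc3)(c3ccccc3)C(C)(C)C)[C@H]12 | intermediate
9 | (3aR,5S,6R,6aR)-6-{[(tert-butyldiphenylsilyl)oxy]methyl}-5-{[1-(2-nitrobenzenesulfonyl)hydrazinyl]methyl}hexahydro-1H-cyclopenta[c]furan-1-one | O=C1OC[C@@H]2C[C@H](CN(N)S(=O)(=O)c3ccccc3[N+](=O)[O-])[C@@H](CO[Si](c3ccccc3)(c3ccccc3)C(C)(C)C)[C@H]12 | intermediate (not isolated)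
10 | (3aR,5S,6R,6aR)-6-{[(tert-butyldiphenylsilyl)oxy]methyl}-5-(diazenylmethyl)hexahydro-1H-cyclopenta[c]furan-1-one | O=C1OC[C@@H]2C[C@H](CN=N)[C@@H](CO[Si](c3ccccc3)(c3ccccc3)C(C)(C)C)[C@H]12 | intermediate (not isolated)
11 | (3aR,5S,6R,6aR)-6-{[(tert-butyldiphenylsilyl)oxy]methyl}-5-methylhexahydro-1H-cyclopenta[c]furan-1-one | O=C1OC[C@@H]2C[C@H](C)[C@@H](CO[Si](c3ccccc3)(c3ccccc3)C(C)(C)C)[C@H]12 | intermediate
12 | lithium enolate of 11 (C1=C6a enolate; 3aR,5S,6R) | [Li+].[O-]C=1OC[C@@H]2C[C@H](C)[C@@H](CO[Si](c3ccccc3)(c3ccccc3)C(C)(C)C)C=12 | intermediate (not isolated)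
13 | (3aR,5S,6R,6aR)-6-{[(tert-butyldiphenylsilyl)oxy]methyl}-5,6a-dimethylhexahydro-1H-cyclopenta[c]furan-1-one | O=C1OC[C@@H]2C[C@H](C)[C@@H](CO[Si](c3ccccc3)(c3ccccc3)C(C)(C)C)[C@]12C | intermediate
14 | (3aR,5S,6R,6aR)-6-{[(tert-butyldiphenylsilyl)oxy]methyl}-5,6a-dimethylhexahydro-1H-cyclopenta[c]furan-1-ol (anomers) | OC1OC[C@@H]2C[C@H](C)[C@@H](CO[Si](c3ccccc3)(c3ccccc3)C(C)(C)C)[C@]12C | intermediate
15 | methyl (2E)-3-[(1R,2R,3S,5R)-2-{[(tert-butyldiphenylsilyl)oxy]methyl}-5-(hydroxymethyl)-1,3-dimethylcyclopentyl]prop-2-enoate | OC[C@@H]1C[C@H](C)[C@@H](CO[Si](c2ccccc2)(c2ccccc2)C(C)(C)C)[C@]1(C)/C=C/C(=O)OC | intermediate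
16 | methyl 3-[(1R,2R,3S,5R)-2-{[(tert-butyldiphenylsilyl)oxy]methyl}-5-(hydroxymethyl)-1,3-dimethylcyclopentyl]propanoate | OC[C@@H]1C[C@H](C)[C@@H](CO[Si](c2ccccc2)(c2ccccc2)C(C)(C)C)[C@]1(C)CCC(=O)OC | intermediate
17 | methyl 3-[(1S,2R,3S,5R)-2-{[(tert-butyldiphenylsilyl)oxy]methyl}-5-formyl-1,3-dimethylcyclopentyl]propanoate | O=C[C@@H]1C[C@H](C)[C@@H](CO[Si](c2ccccc2)(c2ccccc2)C(C)(C)C)[C@]1(C)CCC(=O)OC | intermediate
18 | methyl 3-[(1R,2R,3S,5S)-2-{[(tert-butyldiphenylsilyl)oxy]methyl}-1,3-dimethyl-5-(2-methylprop-1-en-1-yl)cyclopentyl]propanoate | CC(C)=C[C@@H]1C[C@H](C)[C@@H](CO[Si](c2ccccc2)(c2ccccc2)C(C)(C)C)[C@]1(C)CCC(=O)OC | intermediate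
19 | methyl 3-[(1R,2R,3S,5S)-2-(hydroxymethyl)-1,3-dimethyl-5-(2-methylprop-1-en-1-yl)cyclopentyl]propanoate | CC(C)=C[C@@H]1C[C@H](C)[C@@H](CO)[C@]1(C)CCC(=O)OC | intermediate
20 | umbelliferone, 7-hydroxy-2H-chromen-2-one | Oc1ccc2ccc(=O)oc2c1 | starting material
21 | methyl 3-[(1R,2R,3S,5S)-1,3-dimethyl-5-(2-methylprop-1-en-1-yl)-2-{[(2-oxo-2H-chromen-7-yl)oxy]methyl}cyclopentyl]propanoate | CC(C)=C[C@@H]1C[C@H](C)[C@@H](COc2ccc3ccc(=O)oc3c2)[C@]1(C)CCC(=O)OC | intermediate
22 | (2Z)-3-[4-({(1R,2R,3S,5S)-2-(2-carboxyethyl)-2,5-dimethyl-3-(2-methylprop-1-en-1-yl)cyclopentyl}methoxy)-2-hydroxyphenyl]prop-2-enoic acid (ring-opened coumarin, shown as the neutral acid) | CC(C)=C[C@@H]1C[C@H](C)[C@@H](COc2ccc(/C=C\C(=O)O)c(O)c2)[C@]1(C)CCC(=O)O | intermediate (not isolated)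
23 | ferulsinaic acid, 3-[(1R,2R,3S,5S)-1,3-dimethyl-5-(2-methylprop-1-en-1-yl)-2-{[(2-oxo-2H-chromen-7-yl)oxy]methyl}cyclopentyl]propanoic acid | CC(C)=C[C@@H]1C[C@H](C)[C@@H](COc2ccc3ccc(=O)oc3c2)[C@]1(C)CCC(=O)O | target

**Count**

Total steps: 14. Longest linear sequence: 14 steps (1 → 23); 4 and 20 enter convergently.

**Steps most likely to fail**

1. Step 8 (Wittig on the lactol). The neopentyl-type lactol may open too slowly for the stabilised ylide, and the freed primary alcohol may add back to the new enoate (oxa-Michael closure to a tetrahydrofuran). Fallback: the hydroxyl is removed from play before any acceptor exists. Lactone 13 is opened with Me2AlN(OMe)Me to the hydroxy Weinreb amide F1, which is oxidised at once (Dess–Martin) to the aldehyde amide F2. Isopropylidene Wittig olefination gives the isobutenyl Weinreb amide F3, DIBAL-H reduction gives the isobutenyl aldehyde F4, and Horner–Wadsworth–Emmons olefination with trimethyl phosphonoacetate gives the isobutenyl enoate F5. Copper hydride conjugate reduction (Stryker's reagent), which leaves the trisubstituted alkene alone, returns to 18.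

2. Step 3 (catalytic Diels–Alder). The γ-silyloxy crotonate may react sluggishly, or endo and enantiofacial control may erode under catalyst control. Fallback: control is handed to a covalently bound auxiliary. Ester 3 is saponified (LiOH) to (2E)-4-[(tert-butyldiphenylsilyl)oxy]but-2-enoic acid F6, which is acylated through its pivaloyl mixed anhydride onto lithiated (R)-4-benzyl-1,3-oxazolidin-2-one to give the enoyl imide F7. The Et2AlCl-promoted, chelate-controlled endo Diels–Alder reaction with 4 gives the imide adduct F8, and LiOH/H2O2 cleavage gives the norbornene carboxylic acid F9. Ozonolysis, NaBH4 reduction and acidification of F9 give lactone 8 directly.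

3. Step 13 (Mitsunobu etherification). Displacement at the β,β′-branched carbinol carbon may be too slow, so that the alkoxyphosphonium ion is diverted to elimination or to alkylation of the reduced azo ester. Fallback: the other C–O bond of the ether is made instead. Palladium-catalysed C–O coupling of alcohol 19 with commercial 7-bromo-2H-chromen-2-one (tBuBrettPhos Pd precatalyst, Cs2CO3, toluene, 90 °C) gives 21 without substitution at the hindered carbon; no new intermediate is formed (F0, none).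

**Further compounds**

F1 | step 8 | hydroxy Weinreb amide, (1R,2R,3S,5R)-2-{[(tert-butyldiphenylsilyl)oxy]methyl}-5-(hydroxymethyl)-N-methoxy-N,1,3-trimethylcyclopentane-1-carboxamide | OC[C@@H]1C[C@H](C)[C@@H](CO[Si](c2ccccc2)(c2ccccc2)C(C)(C)C)[C@]1(C)C(=O)N(C)OC
F2 | step 8 | aldehyde amide, 5-formyl analogue of F1 (ring configuration as drawn) | O=C[C@@H]1C[C@H](C)[C@@H](CO[Si](c2ccccc2)(c2ccccc2)C(C)(C)C)[C@]1(C)C(=O)N(C)OC
F3 | step 8 | isobutenyl Weinreb amide, 5-(2-methylprop-1-en-1-yl) analogue of F1 | CC(C)=C[C@@H]1C[C@H](C)[C@@H](CO[Si](c2ccccc2)(c2ccccc2)C(C)(C)C)[C@]1(C)C(=O)N(C)OC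
F4 | step 8 | isobutenyl aldehyde, 2-{[(tert-butyldiphenylsilyl)oxy]methyl}-1,3-dimethyl-5-(2-methylprop-1-en-1-yl)cyclopentane-1-carbaldehyde | CC(C)=C[C@@H]1C[C@H](C)[C@@H](CO[Si](c2ccccc2)(c2ccccc2)C(C)(C)C)[C@]1(C)C=O
F5 | step 8 | isobutenyl enoate, methyl (2E)-3-[2-{[(tert-butyldiphenylsilyl)oxy]methyl}-1,3-dimethyl-5-(2-methylprop-1-en-1-yl)cyclopentyl]prop-2-enoate | CC(C)=C[C@@H]1C[C@H](C)[C@@H](CO[Si](c2ccccc2)(c2ccccc2)C(C)(C)C)[C@]1(C)/C=C/C(=O)OC
F6 | step 3 | (2E)-4-[(tert-butyldiphenylsilyl)oxy]but-2-enoic acid | OC(=O)/C=C/CO[Si](c1ccccc1)(c1ccccc1)C(C)(C)C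
F7 | step 3 | enoyl imide, (4R)-4-benzyl-3-{(2E)-4-[(tert-butyldiphenylsilyl)oxy]but-2-enoyl}-1,3-oxazolidin-2-one | O=C(/C=C/CO[Si](c1ccccc1)(c1ccccc1)C(C)(C)C)N1[C@H](Cc2ccccc2)COC1=O
F8 | step 3 | imide adduct, (4R)-4-benzyl-3-[(1S,2R,3R,4R)-3-{[(tert-butyldiphenylsilyl)oxy]methyl}bicyclo[2.2.1]hept-5-ene-2-carbonyl]-1,3-oxazolidin-2-one | C1=C[C@@H]2C[C@H]1[C@@H](CO[Si](c3ccccc3)(c3ccccc3)C(C)(C)C)[C@@H]2C(=O)N1[C@H](Cc2ccccc2)COC1=O
F9 | step 3 | norbornene carboxylic acid, (1S,2R,3R,4R)-3-{[(tert-butyldiphenylsilyl)oxy]methyl}bicyclo[2.2.1]hept-5-ene-2-carboxylic acid | C1=C[C@@H]2C[C@H]1[C@@H](CO[Si](c3ccccc3)(c3ccccc3)C(C)(C)C)[C@@H]2C(=O)O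
F0 | step 13 | none | none
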